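## The problem

Target 24 is (5S,6S,7R,8S)-5,6,7,8-tetrahydroxy-2-[2-(3-hydroxy-4-methoxyphenyl)ethyl]-5,6,7,8-tetrahydro-4H-chromen-4-one; chromone numbering is kept for its carbons at every stage of the plan. A 4-pyranone (ring A) is fused through its C4a=C8a double bond to a six-membered carbocycle (ring B) whose four sp3 carbons C5 to C8 are all secondary carbinols, and C2 carries a two-carbon chain to an isovanillyl ring (ring C). The hydroxyls on C5, C6 and C8 lie on one face of ring B and that on C7 on the other: C5/C8 and C5/C6 are cis, C6/C7 and C7/C8 are trans. C6 and C7 can be derived from C5, because a free 5-hydroxyl can steer an oxidant to one face of a C6=C7 bond and then decide which end of the epoxide is opened. C5 and C8 lie on opposite flanks of the pyranone double bond, too far apart to control each other, so each needs its own source of chirality. The pyranone has two carbons alpha to the carbonyl, C3 and C4a, and only C4a may carry a carbon substituent, so ring A must be built in a way that tells them apart. The material is fragile: C5–O and C8–O are both allylic to the pyranone double bond, the C8–H is vinylogously acidic and the C5–O bond ionises easily, so any ring B intermediate with a second double bond or a leaving group can eliminate to a flat aromatic chromone. The enabling feature is that C5 and C8 are bonded to the adjacent sp2 carbons C4a and C8a, which hold them cis and coplanar with only the C6–C7 bond between them: vinyl groups on C5 and C8 form a 1,7-diene that can only close to ring B, placing the new double bond where the trans-diol is needed.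

## Retrosynthesis

**Unmasking.** The last bonds cut are those of the protecting groups: the two benzyl–oxygen bonds (phenol and O8) of triol 23 and, one step earlier, the acyl–oxygen bond of 7-benzoate 22. Benzyl is preferred to silyl or acetal protection because it must survive organolithium, iodonium, palladium and ruthenium chemistry and then leave from both positions in one neutral hydrogenolysis. The forward steps must spare the pyranone and the C5–O bond.

**C7–O.** The trans-6,7-diol of 22 is the mark of an epoxide opened with inversion, so the C7–O bond is cut to give syn epoxy alcohol 21. Attack at C7, the carbon distal to the chelating 5-hydroxyl, is what a titanium-bound alkoxide imposes on an external carboxylate. A cis-dihydroxylation would give the wrong relative configuration, and opening at C6 the wrong diastereomer. The forward reaction only has to choose C7 over C6.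

**Epoxide.** Cutting both oxirane C–O bonds leads to allylic alcohol 20, which has only two stereocentres. The 5-hydroxyl is left free and O8 is capped, so that a metal alkoxide–peroxide delivers oxygen to the face the hydroxyl occupies. Because O5 and O8 are cis, this is also the face of the benzyloxy group, which a purely steric epoxidation would avoid.

**C6=C7 (key cut).** Opening ring B at the double bond gives diene 19, a pyranone with a 1-hydroxyallyl arm on C4a and a 1-(benzyloxy)allyl arm on C8a. The neighbouring cuts are less attractive. Cutting C4a–C5 and C8–C8a asks the pyranone double bond to act as a dienophile. Cutting C7–C8 creates two stereocentres in the ring-forming step. The C6=C7 cut creates none and leaves two three-carbon arms with one stereocentre each. The forward metathesis must outrun alkene isomerisation and 1,4-elimination.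

**C5.** The carbinol of 19 is traced to vinyl ketone 18 (C5–H bond, reagent-controlled reduction, since C8 is too remote to direct it). 18 in turn is traced to alkenyl iodide 17 by cutting the C4a–C5 bond (carbonylative cross-coupling). Both operations are neutral, which matters once the C8–H has become vinylogously acidic.

**Ring A.** Cutting the O1–C8a and C4a–I bonds of 17 opens the pyranone to ynone 16, a β-methoxy enone joined to an alkyne. An iodonium-triggered cyclisation puts the halogen on the former alkyne carbon next to the ketone, that is on C4a and not on C3. Halogenating a finished 2,6-disubstituted pyranone could not make that distinction.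

**C4–C4a.** The ynone is cut between carbonyl and alkyne into alkyne 7, which carries C8 as a configurationally secure propargylic stereocentre, and Weinreb amide 14, which carries ring C, the ethylene bridge and the masked 1,3-dicarbonyl. This is the convergent point of the route.

**Fragments.** Alkyne 7 comes through silyl ether 6 from alcohol 5, the slow-reacting enantiomer in an enzymatic resolution of racemate 4, itself from silylacetylene 1 and acrolein 2. The silyl group gives the enzyme the size difference that a bare ethynyl group lacks. Amide 14 comes through enol ether 13 from keto ester 12, made by cutting the benzylic C–C bond into methyl acetoacetate 10 and bromide 9 from commercial alcohol 8.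

## Roads not taken

**Alternative 1:** Enzymatic dearomatisation. The cut is made at the C5–O and C6–O bonds of a flat precursor. A toluene-dioxygenase-type whole-cell oxidation would add two oxygen atoms across C5=C6 of 7-iodo-2-methyl-4H-chromen-4-one A1 and give the cis-dihydrodiol (5S,6S)-5,6-dihydroxy-7-iodo-2-methyl-5,6-dihydro-4H-chromen-4-one A2.
- Merits: one step from an achiral aromatic sets C5 and C6 with the correct cis relationship and absolute sense. It is the shortest way to the oxygenation pattern.
- Weak points: a bicyclic chromone with an electron-poor benzo ring lies outside the usual range of these enzymes. The site of attack (5,6 or 7,8) rests on a directing model for the iodine. A2 is a dihydrodiol that can rearomatise by loss of water. The iodine must then be removed and the C7=C8 bond converted into the trans-7,8-diol with C8 cis to C5. The arylethyl chain must finally be attached through the 2-methyl group under basic conditions that this polyol tolerates badly.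
- Comparison: this road is shorter and its enantiocontrol costs nothing. The chosen plan offers reaction types of known scope, the side chain in place from the start, and a 6,7-diol whose configuration follows from a cyclic, directed sequence.

**Alternative 2:** Diels–Alder on a sulfinylpyranone. The cut is at C4a–C5 and C8–C8a. 2-{2-[3-(benzyloxy)-4-methoxyphenyl]ethyl}-5-(4-methylbenzenesulfinyl)-4H-pyran-4-one A3 (as the enantiomer of the sulfoxide that gives the 5R,8S product) would add (1E,3E)-1,4-bis(tert-butyldimethylsilyloxy)buta-1,3-diene A4 across its sulfinyl-bearing double bond. Thermal loss of the sulfur group as its sulfenic acid would restore the pyranone and give (5R,8S)-2-{2-[3-(benzyloxy)-4-methoxyphenyl]ethyl}-5,8-bis(tert-butyldimethylsilyloxy)-5,8-dihydro-4H-chromen-4-one A5.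
- Merits: ring B and both flanking carbinol centres, cis by the suprafacial addition, arise in one convergent operation with an auxiliary that removes itself. The stage of compound 20 would be reached in roughly half the steps and without a resolution.
- Weak points: the pyranone double bond is a vinylogous ester and a poor dienophile even with sulfinyl activation, so forcing conditions meet a heat-sensitive diene and an adduct that can aromatise by loss of silanol. The facial preference of sulfinyl dienophiles depends on the S–O conformation. A5 carries two identical silyl ethers on C5 and C8, which must be told apart before the directed epoxidation and the regioselective opening.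
- Comparison: if the cycloaddition worked, this would be the more economical route. The chosen plan pays in step count for oxygens at C5 and C8 that differ by construction and for two stereocentres set independently by well-understood reagent control.

**Alternative 3:** Vinylogous Mukaiyama aldol closing C7–C8. The cut is at C7–C8. 2-[(Benzyloxy)methyl]-6-{2-[3-(benzyloxy)-4-methoxyphenyl]ethyl}-3-[(1S,2S)-1,2,3,3-tetrakis(benzyloxy)propyl]-4H-pyran-4-one A6 would be converted by a silyl triflate and a hindered amine into a 2-alkylidene-4-silyloxypyran. Its C8 would attack the oxocarbenium ion formed from the C7 acetal, giving (5S,6S,7R,8S)-5,6,7,8-tetrakis(benzyloxy)-2-{2-[3-(benzyloxy)-4-methoxyphenyl]ethyl}-5,6,7,8-tetrahydro-4H-chromen-4-one A7.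
- Merits: C5 and C6 can be bought from the chiral pool, every oxygen is already a benzyl ether, and a single hydrogenolysis ends the synthesis. This end-game is better than the chosen one, which needs four steps after ring closure and must solve an epoxide regiochemistry.
- Weak points: one cyclisation must set both C7 and C8 (7,8-trans, 8 cis to 5) through an exocyclic dienol ether and an oxocarbenium ion of uncertain geometry. The C5 ether is itself ionisable under the Lewis acid. A6 still needs a pyranone functionalised selectively at C4a with a stereocentre next to the ring, the same problem the chosen route solves.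
- Comparison: the chosen plan forms ring B in a step that creates no stereocentre, then sets C6 and C7 on a rigid ring under the direction of C5.

Key step: step 12

Assumption: the E enol ether of ynone 16 equilibrates with its Z isomer under the acidic iodocyclisation conditions of step 9, so that the geometry needed for ring closure is reached in the flask.

## Route

Step 1
Reactants: 1 trimethylsilylacetylene; 2 acrolein
Product: 4 rac-5-(trimethylsilyl)pent-1-en-4-yn-3-ol, via lithium (trimethylsilyl)acetylide 3 (not isolated)
Conditions: n-BuLi, THF, −78 °C; then 2, −78 °C; aq. NH4Cl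
Reagents that add atoms: none
Why: 1,2-addition of an alkynyllithium to an enal; the hard nucleophile attacks the aldehyde carbon, and the silyl group provides the size difference between the two unsaturated substituents that the enzyme of step 2 needs.

Step 2
Reactants: 4 rac-5-(trimethylsilyl)pent-1-en-4-yn-3-ol
Product: 5 (S)-5-(trimethylsilyl)pent-1-en-4-yn-3-ol
Conditions: Pseudomonas fluorescens lipase (Amano AK), vinyl acetate, hexane, 30 °C, stopped just beyond half conversion; chromatography
Reagents that add atoms: none
Why: Lipase-catalysed kinetic resolution by irreversible transesterification; by the Kazlauskas rule the enantiomer with the large silylethynyl and medium vinyl group in the R arrangement is acetylated, so running past half conversion should leave the S alcohol in high enantiomeric purity. This fixes the configuration of C8 of the target.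

Step 3
Reactants: 5 (S)-5-(trimethylsilyl)pent-1-en-4-yn-3-ol
Product: 7 (S)-3-(benzyloxy)pent-1-en-4-yne, via (S)-3-(benzyloxy)-5-(trimethylsilyl)pent-1-en-4-yne 6 (not isolated)
Conditions: NaH, BnBr, n-Bu4NI (cat.), THF, 0 °C → rt; then MeOH, K2CO3 (cat.), rt
Reagents that add atoms: benzyl bromide, BrCc1ccccc1
Why: Williamson etherification of the alkoxide, then methanolysis of the C(sp)–Si bond; neither operation touches the C–H of the stereocentre, and the non-volatile silyl ether is desilylated only after benzylation to avoid handling the volatile parent enynol.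

Step 4
Reactants: 8 3-(benzyloxy)-4-methoxybenzyl alcohol
Product: 9 3-(benzyloxy)-4-methoxybenzyl bromide
Conditions: PBr3, CH2Cl2, 0 °C
Reagents that add atoms: phosphorus tribromide, BrP(Br)Br
Why: Conversion of a benzylic alcohol into the bromide through its phosphite ester; the electron-rich bromide is used at once.

Step 5
Reactants: 10 methyl acetoacetate; 9 3-(benzyloxy)-4-methoxybenzyl bromide
Product: 12 methyl 5-[3-(benzyloxy)-4-methoxyphenyl]-3-oxopentanoate, via methyl acetoacetate dianion 11 (not isolated)
Conditions: NaH, THF, 0 °C; n-BuLi, 0 °C; then 9, 0 °C → rt; aq. NH4Cl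
Reagents that add atoms: none
Why: Acetoacetate dianion alkylation; the second, more basic carbanion at the terminal carbon is alkylated selectively, which joins ring C and the ethylene bridge to the future C2.

Step 6
Reactants: 12 methyl 5-[3-(benzyloxy)-4-methoxyphenyl]-3-oxopentanoate
Product: 13 methyl (E)-5-[3-(benzyloxy)-4-methoxyphenyl]-3-methoxypent-2-enoate
Conditions: HC(OMe)3, MeOH, H2SO4 (cat.), rt → 50 °C
Reagents that add atoms: trimethyl orthoformate, COC(OC)OC
Why: Acid-catalysed enol ether formation from a β-keto ester through its dimethyl ketal; thermodynamic control gives the conjugated E isomer and places the future ring oxygen O1 unambiguously on C2.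

Step 7
Reactants: 13 methyl (E)-5-[3-(benzyloxy)-4-methoxyphenyl]-3-methoxypent-2-enoate
Product: 14 (E)-5-[3-(benzyloxy)-4-methoxyphenyl]-N,3-dimethoxy-N-methylpent-2-enamide
Conditions: MeNH(OMe)·HCl, i-PrMgCl, THF, −20 → 0 °C
Reagents that add atoms: N,O-dimethylhydroxylamine hydrochloride, CNOC.Cl
Why: Weinreb amide formation by aminolysis of the ester with the chloromagnesium amide generated in the flask; the amide is the acyl donor that stops at the ketone in step 8.

Step 8
Reactants: 7 (S)-3-(benzyloxy)pent-1-en-4-yne; 14 (E)-5-[3-(benzyloxy)-4-methoxyphenyl]-N,3-dimethoxy-N-methylpent-2-enamide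
Product: 16 (3E,8S)-8-(benzyloxy)-1-[3-(benzyloxy)-4-methoxyphenyl]-3-methoxydeca-3,9-dien-6-yn-5-one, via (S)-3-(benzyloxy)pent-1-en-4-ynyllithium 15 (not isolated)
Conditions: n-BuLi, THF, −78 °C; then 14, −78 → −20 °C; cold aq. NH4Cl
Reagents that add atoms: none
Why: Acylation of an alkynyllithium by a Weinreb amide; the chelated tetrahedral adduct collapses only on work-up, so no second addition occurs. At −78 °C only the acetylenic C–H is removed, so the propargylic stereocentre is preserved.

Step 9
Reactants: 16 (3E,8S)-8-(benzyloxy)-1-[3-(benzyloxy)-4-methoxyphenyl]-3-methoxydeca-3,9-dien-6-yn-5-one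
Product: 17 2-[(1S)-1-(benzyloxy)prop-2-en-1-yl]-6-{2-[3-(benzyloxy)-4-methoxyphenyl]ethyl}-3-iodo-4H-pyran-4-one
Conditions: ICl (1.2 equiv), CH2Cl2, −78 → 0 °C; aq. Na2S2O3
Reagents that add atoms: iodine monochloride, ClI
Why: ICl-induced 6-endo-dig iodocyclisation of an alkynone carrying a β-methoxy group, the reaction type that converts 2-methoxyaryl alkynyl ketones into 3-iodochromones: the iodonium ion activates the triple bond, the enol-ether oxygen closes ring A at C8a and chloride removes the methyl group as chloromethane. Iodine can only end on C4a, the former alkyne carbon next to the ketone, and the acidic, base-free medium both leaves the C8–H untouched and lets the E enol ether reach the Z geometry needed for closure.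

Step 10
Reactants: 17 2-[(1S)-1-(benzyloxy)prop-2-en-1-yl]-6-{2-[3-(benzyloxy)-4-methoxyphenyl]ethyl}-3-iodo-4H-pyran-4-one
Product: 18 2-[(1S)-1-(benzyloxy)prop-2-en-1-yl]-6-{2-[3-(benzyloxy)-4-methoxyphenyl]ethyl}-3-(prop-2-enoyl)-4H-pyran-4-one
Conditions: PdCl2(PPh3)2 (5 mol %), CH2=CHSnBu3, CO (3 atm), THF, 50 °C
Reagents that add atoms: carbon monoxide, [C-]#[O+]; tributyl(vinyl)stannane, C=C[Sn](CCCC)(CCCC)CCCC
Why: Carbonylative Stille coupling: oxidative addition of the alkenyl iodide to zerovalent palladium formed in situ, CO insertion, vinyl transfer from tin and reductive elimination give the vinyl ketone, forming the C4a–C5 bond. The medium is neutral, so C8 is not deprotonated, and CO pressure favours insertion over direct vinyl coupling.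

Step 11
Reactants: 18 2-[(1S)-1-(benzyloxy)prop-2-en-1-yl]-6-{2-[3-(benzyloxy)-4-methoxyphenyl]ethyl}-3-(prop-2-enoyl)-4H-pyran-4-one
Product: 19 2-[(1S)-1-(benzyloxy)prop-2-en-1-yl]-6-{2-[3-(benzyloxy)-4-methoxyphenyl]ethyl}-3-[(1R)-1-hydroxyprop-2-en-1-yl]-4H-pyran-4-one
Conditions: (S)-1-methyl-3,3-diphenyltetrahydro-1H,3H-pyrrolo[1,2-c][1,3,2]oxazaborole (0.5 equiv), catecholborane, toluene, −78 °C
Reagents that add atoms: none
Why: CBS reduction: the oxazaborolidine binds the ketone lone pair anti to the larger, doubly ortho-substituted pyranonyl group and delivers hydride to the face that gives the R carbinol with the S catalyst, so C5 is set by reagent control. Catecholborane at −78 °C is chosen to avoid hydroboration and conjugate reduction of the vinyl group, and the vinylogous-ester carbonyl of ring A is not reduced.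

Step 12
Reactants: 19 2-[(1S)-1-(benzyloxy)prop-2-en-1-yl]-6-{2-[3-(benzyloxy)-4-methoxyphenyl]ethyl}-3-[(1R)-1-hydroxyprop-2-en-1-yl]-4H-pyran-4-one
Product: 20 (5R,8S)-8-(benzyloxy)-2-{2-[3-(benzyloxy)-4-methoxyphenyl]ethyl}-5-hydroxy-5,8-dihydro-4H-chromen-4-one
Conditions: RuCl2(=CHPh)(H2IMes)(PCy3) (second-generation Grubbs catalyst, 5 mol %), 1,4-benzoquinone (10 mol %), CH2Cl2 (5 mM), 40 °C
Reagents that add atoms: none
Why: Ring-closing alkene metathesis: the ruthenium benzylidene exchanges with one terminal vinyl group (probably that of the free allylic alcohol), the new alkylidene adds across the second vinyl group to a ruthenacyclobutane, and cycloreversion releases the cyclic alkene and a methylidene that carries the chain, with loss of ethylene as driving force. The closest known reaction type is the metathesis of 1,7-dienes bearing two allylic oxygen substituents to cyclohex-2-ene-1,4-diol derivatives, as used for conduritols. Ring B closes as a six-membered carbocycle by joining the two vinyl termini, so the only new bond is C6=C7 and it is necessarily cis. No stereocentre is created; C5 and C8 are carried through unchanged and their descriptors R and S correspond to the cis arrangement across the ring. The selectivity needed is chemoselectivity for the two monosubstituted alkenes over the electron-poor, fully substituted pyranone double bonds, which the catalyst should leave alone. Cyclisation over oligomerisation is secured by the C4a=C8a bond, which holds the two arms cis and coplanar, and by dilution. The neutral medium, the moderate temperature and the benzoquinone additive are meant to suppress ruthenium hydride chemistry, which would isomerise the allylic alcohol or move the new double bond and so open the way to aromatisation.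

Step 13
Reactants: 20 (5R,8S)-8-(benzyloxy)-2-{2-[3-(benzyloxy)-4-methoxyphenyl]ethyl}-5-hydroxy-5,8-dihydro-4H-chromen-4-one
Product: 21 (5S,6S,7S,8S)-8-(benzyloxy)-2-{2-[3-(benzyloxy)-4-methoxyphenyl]ethyl}-6,7-epoxy-5-hydroxy-5,6,7,8-tetrahydro-4H-chromen-4-one
Conditions: VO(acac)2 (5 mol %), t-BuOOH (in decane), CH2Cl2, 0 °C → rt
Reagents that add atoms: tert-butyl hydroperoxide, CC(C)(C)OO
Why: Hydroxyl-directed epoxidation of a cyclic allylic alcohol: the vanadium alkoxide of the 5-hydroxyl carries the alkyl peroxide and delivers oxygen to the face it occupies, so C6 and C7 are set syn to O5 (and therefore to O8) under the control of C5. The pyranone double bonds are too electron-poor to react.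

Step 14
Reactants: 21 (5S,6S,7S,8S)-8-(benzyloxy)-2-{2-[3-(benzyloxy)-4-methoxyphenyl]ethyl}-6,7-epoxy-5-hydroxy-5,6,7,8-tetrahydro-4H-chromen-4-one
Product: 22 (5S,6S,7R,8S)-8-(benzyloxy)-2-{2-[3-(benzyloxy)-4-methoxyphenyl]ethyl}-5,6-dihydroxy-4-oxo-5,6,7,8-tetrahydro-4H-chromen-7-yl benzoate
Conditions: Ti(OiPr)4 (1.5 equiv), PhCO2H (1.5 equiv), CH2Cl2, rt
Reagents that add atoms: benzoic acid, OC(=O)c1ccccc1
Why: Titanium-alkoxide-mediated opening of a 2,3-epoxy alcohol by a carboxylic acid at the carbon distal to the hydroxyl: the 5-alkoxide and the epoxide oxygen chelate titanium and benzoate attacks C7 from the opposite face. C7 is inverted to R while C6 keeps the oxygen delivered in step 13, which gives the 5,6-cis-6,7-trans-7,8-trans pattern of the target.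

Step 15
Reactants: 22 (5S,6S,7R,8S)-8-(benzyloxy)-2-{2-[3-(benzyloxy)-4-methoxyphenyl]ethyl}-5,6-dihydroxy-4-oxo-5,6,7,8-tetrahydro-4H-chromen-7-yl benzoate
Product: 23 (5S,6S,7R,8S)-8-(benzyloxy)-2-{2-[3-(benzyloxy)-4-methoxyphenyl]ethyl}-5,6,7-trihydroxy-5,6,7,8-tetrahydro-4H-chromen-4-one
Conditions: K2CO3 (0.3 equiv), MeOH, 0 °C
Reagents that add atoms: none
Why: Base-catalysed transesterification of the benzoate to methyl benzoate; substoichiometric carbonate at 0 °C is chosen to keep deprotonation at C8 slow, and any acyl migration to a neighbouring hydroxyl is harmless because it does not change configuration.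

Step 16
Reactants: 23 (5S,6S,7R,8S)-8-(benzyloxy)-2-{2-[3-(benzyloxy)-4-methoxyphenyl]ethyl}-5,6,7-trihydroxy-5,6,7,8-tetrahydro-4H-chromen-4-one
Product: 24 (5S,6S,7R,8S)-5,6,7,8-tetrahydroxy-2-[2-(3-hydroxy-4-methoxyphenyl)ethyl]-5,6,7,8-tetrahydro-4H-chromen-4-one
Conditions: H2 (1 atm), Pd/C (10 %), EtOAc–MeOH, rt
Reagents that add atoms: none
Why: Hydrogenolysis of the aryl benzyl ether and the 8-O-benzyl ether on palladium under neutral conditions; at one atmosphere the pyranone ring is not expected to be reduced and no stereocentre is touched.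

## Compound list

1 | trimethylsilylacetylene | C#C[Si](C)(C)C | starting material
2 | acrolein | C=CC=O | starting material
3 | lithium (trimethylsilyl)acetylide | [Li]C#C[Si](C)(C)C | intermediate
4 | rac-5-(trimethylsilyl)pent-1-en-4-yn-3-ol | C=CC(O)C#C[Si](C)(C)C | intermediate
5 | (S)-5-(trimethylsilyl)pent-1-en-4-yn-3-ol | C=C[C@H](O)C#C[Si](C)(C)C | intermediate
6 | (S)-3-(benzyloxy)-5-(trimethylsilyl)pent-1-en-4-yne | C=C[C@H](OCc1ccccc1)C#C[Si](C)(C)C | intermediate
7 | (S)-3-(benzyloxy)pent-1-en-4-yne | C=C[C@H](OCc1ccccc1)C#C | intermediate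
8 | 3-(benzyloxy)-4-methoxybenzyl alcohol | COc1ccc(CO)cc1OCc1ccccc1 | starting material
9 | 3-(benzyloxy)-4-methoxybenzyl bromide | COc1ccc(CBr)cc1OCc1ccccc1 | intermediate
10 | methyl acetoacetate | CC(=O)CC(=O)OC | starting material
11 | methyl acetoacetate dianion (sodium lithium salt) | [Na+].[Li+].[CH2-]C([O-])=CC(=O)OC | intermediate
12 | methyl 5-[3-(benzyloxy)-4-methoxyphenyl]-3-oxopentanoate | COC(=O)CC(=O)CCc1ccc(OC)c(OCc2ccccc2)c1 | intermediate
13 | methyl (E)-5-[3-(benzyloxy)-4-methoxyphenyl]-3-methoxypent-2-enoate | CO/C(CCc1ccc(OC)c(OCc2ccccc2)c1)=C/C(=O)OC | intermediate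
14 | (E)-5-[3-(benzyloxy)-4-methoxyphenyl]-N,3-dimethoxy-N-methylpent-2-enamide | CO/C(CCc1ccc(OC)c(OCc2ccccc2)c1)=C/C(=O)N(C)OC | intermediate
15 | (S)-3-(benzyloxy)pent-1-en-4-ynyllithium | [Li]C#C[C@@H](OCc1ccccc1)C=C | intermediate
16 | (3E,8S)-8-(benzyloxy)-1-[3-(benzyloxy)-4-methoxyphenyl]-3-methoxydeca-3,9-dien-6-yn-5-one | CO/C(CCc1ccc(OC)c(OCc2ccccc2)c1)=C/C(=O)C#C[C@@H](OCc1ccccc1)C=C | intermediate
17 | 2-[(1S)-1-(benzyloxy)prop-2-en-1-yl]-6-{2-[3-(benzyloxy)-4-methoxyphenyl]ethyl}-3-iodo-4H-pyran-4-one | COc1ccc(CCc2cc(=O)c(I)c(o2)[C@@H](OCc3ccccc3)C=C)cc1OCc1ccccc1 | intermediate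
18 | 2-[(1S)-1-(benzyloxy)prop-2-en-1-yl]-6-{2-[3-(benzyloxy)-4-methoxyphenyl]ethyl}-3-(prop-2-enoyl)-4H-pyran-4-one | COc1ccc(CCc2cc(=O)c(C(=O)C=C)c(o2)[C@@H](OCc3ccccc3)C=C)cc1OCc1ccccc1 | intermediate
19 | 2-[(1S)-1-(benzyloxy)prop-2-en-1-yl]-6-{2-[3-(benzyloxy)-4-methoxyphenyl]ethyl}-3-[(1R)-1-hydroxyprop-2-en-1-yl]-4H-pyran-4-one | COc1ccc(CCc2cc(=O)c([C@H](O)C=C)c(o2)[C@@H](OCc3ccccc3)C=C)cc1OCc1ccccc1 | intermediate
20 | (5R,8S)-8-(benzyloxy)-2-{2-[3-(benzyloxy)-4-methoxyphenyl]ethyl}-5-hydroxy-5,8-dihydro-4H-chromen-4-one | COc1ccc(CCc2cc(=O)c3c(o2)[C@@H](OCc4ccccc4)C=C[C@H]3O)cc1OCc1ccccc1 | intermediate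
21 | (5S,6S,7S,8S)-8-(benzyloxy)-2-{2-[3-(benzyloxy)-4-methoxyphenyl]ethyl}-6,7-epoxy-5-hydroxy-5,6,7,8-tetrahydro-4H-chromen-4-one (epoxide cis to O5 and O8) | COc1ccc(CCc2cc(=O)c3c(o2)[C@@H](OCc4ccccc4)[C@H]5O[C@H]5[C@H]3O)cc1OCc1ccccc1 | intermediate
22 | (5S,6S,7R,8S)-8-(benzyloxy)-2-{2-[3-(benzyloxy)-4-methoxyphenyl]ethyl}-5,6-dihydroxy-4-oxo-5,6,7,8-tetrahydro-4H-chromen-7-yl benzoate | COc1ccc(CCc2cc(=O)c3c(o2)[C@@H](OCc4ccccc4)[C@H](OC(=O)c4ccccc4)[C@@H](O)[C@H]3O)cc1OCc1ccccc1 | intermediate
23 | (5S,6S,7R,8S)-8-(benzyloxy)-2-{2-[3-(benzyloxy)-4-methoxyphenyl]ethyl}-5,6,7-trihydroxy-5,6,7,8-tetrahydro-4H-chromen-4-one | COc1ccc(CCc2cc(=O)c3c(o2)[C@@H](OCc4ccccc4)[C@H](O)[C@@H](O)[C@H]3O)cc1OCc1ccccc1 | intermediate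
24 | (5S,6S,7R,8S)-5,6,7,8-tetrahydroxy-2-[2-(3-hydroxy-4-methoxyphenyl)ethyl]-5,6,7,8-tetrahydro-4H-chromen-4-one | COc1ccc(CCc2cc(=O)c3c(o2)[C@@H](O)[C@H](O)[C@@H](O)[C@H]3O)cc1O | target

## Step count and least certain steps

Total: 16 steps. Longest linear sequence: 13 steps (8 to 24, steps 4 to 16); the alkyne branch (steps 1 to 3) joins at step 8.

**Step 12 (key step).** The likely failure is not the ring closure but what ruthenium hydride species do beside it: redox isomerisation of the free allylic alcohol to an ethyl ketone, or migration of the new double bond into conjugation, after which 1,4-elimination of water or benzyl alcohol gives an aromatic chromone. Coordination of the catalyst by the hydroxyl and the pyranone carbonyl could also slow turnover. The fallback keeps the disconnection but closes the ring on a fully protected diene. It sets out from 19, which is silylated (TESCl, imidazole, CH2Cl2) to the 5-O-triethylsilyl ether of diene 19 F1. The same ruthenium complex closes this to the 5-O-triethylsilyl ether of dihydrochromone 20 F2, and buffered HF·pyridine (THF, 0 °C) returns the route to 20.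

**Step 9.** Three processes can compete with the cyclisation: the E enol ether may not isomerise fast enough to bring its oxygen within reach of the activated alkyne; the iodonium source may attack the vinylogous-ester carbon C3, the terminal alkene or ring C; and ICl may simply add across the triple bond. The fallback sets out from 16 and reaches the iodide by three known operations that place iodine through the nucleophilicity of an enaminone. Pyrrolidine (CH2Cl2, 0 °C) adds to the ynone to give (3E,6E,8S)-8-(benzyloxy)-1-[3-(benzyloxy)-4-methoxyphenyl]-3-methoxy-7-(pyrrolidin-1-yl)deca-3,6,9-trien-5-one F3. N-Iodosuccinimide (CH2Cl2, 0 °C) iodinates the enaminone carbon, by far the most electron-rich position, to give the 6-iodo enaminone F4. Aqueous trifluoroacetic acid then hydrolyses the enol ether and closes ring A by addition–elimination with loss of pyrrolidine, which rejoins the route at 17.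

**Step 10.** Direct vinyl transfer without CO insertion is the main risk on a hindered alkenylpalladium, followed by polymerisation of, or conjugate addition to, the doubly activated vinyl ketone. The fallback sets out from 17. A Nozaki–Hiyama–Kishi coupling with acrolein 2 (CrCl2, NiCl2 cat., DMF, rt), equally neutral, gives the carbinols epimeric at C5 F5, and Dess–Martin periodinane (NaHCO3, CH2Cl2, 0 °C) oxidises them to 18.

**Step 11.** Poor facial selectivity is possible, because the strongly Lewis basic pyranone carbonyl can hold the boron reagents and allow uncatalysed background reduction, and because the size ranking of the two carbonyl substituents is an extrapolation. Conjugate reduction of the vinyl ketone is the second risk. The fallback replaces asymmetric reduction by kinetic resolution and sets out from 18. Luche reduction (NaBH4, CeCl3·7H2O, MeOH, −78 °C) gives the same epimeric carbinols F5. A Sharpless kinetic resolution (Ti(OiPr)4, D-(−)-diisopropyl tartrate, t-BuOOH, CH2Cl2, −20 °C) then epoxidises the hydroxyallyl arm of the 5S epimer only, converting it into the anti epoxy alcohol 3-{(R)-hydroxy[(2S)-oxiran-2-yl]methyl}pyranone F6. The slow-reacting epimer is 19.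

**Step 14.** Loss of regiocontrol is the concern: both epoxide carbons are flanked by oxygenated carbons and the ring is nearly flat, so chelation is the only bias towards C7; Lewis-acid ionisation at C5 is a second risk. The fallback enforces the regiochemistry by a tether and sets out from 20.
- Boc2O with catalytic DMAP gives the 5-O-tert-butoxycarbonyl derivative of 20 F7.
- mCPBA (NaHCO3, CH2Cl2) should epoxidise this from the face opposite to both oxygen substituents, giving the 5-O-tert-butoxycarbonyl 6,7-epoxide with the oxirane trans to O5 and O8 F8.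
- BF3·OEt2 (CH2Cl2, −40 °C) makes the carbonate carbonyl open the epoxide at C6 in a 5-exo mode with inversion and loss of 2-methylpropene, giving the 5,6-cyclic carbonate of triol 23 F9 with the 7-hydroxyl trans.
- K2CO3 in methanol at 0 °C cleaves the carbonate and rejoins the route at 23.

**Step 15.** Base-induced elimination can compete with methanolysis: deprotonation at the vinylogously acidic C8 with expulsion of the 7-benzoate, followed by aromatisation. The fallback removes the ester from the plan and sets out from 21. The epoxide is opened at C7 with benzyl alcohol under Ti(OCH2Ph)4 (prepared from Ti(OiPr)4 and benzyl alcohol with removal of 2-propanol; benzyl alcohol, 60 °C), a known alcohol variant of the titanium-mediated opening. This gives the 7-O-benzyl ether of 23 F10, and hydrogenolysis (H2, Pd/C, EtOAc–MeOH) leads directly to 24.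

## Further compounds

F1 | step 12 | 2-[(1S)-1-(benzyloxy)prop-2-en-1-yl]-6-{2-[3-(benzyloxy)-4-methoxyphenyl]ethyl}-3-[(1R)-1-(triethylsilyloxy)prop-2-en-1-yl]-4H-pyran-4-one | COc1ccc(CCc2cc(=O)c([C@H](O[Si](CC)(CC)CC)C=C)c(o2)[C@@H](OCc3ccccc3)C=C)cc1OCc1ccccc1
F2 | step 12 | (5R,8S)-8-(benzyloxy)-2-{2-[3-(benzyloxy)-4-methoxyphenyl]ethyl}-5-(triethylsilyloxy)-5,8-dihydro-4H-chromen-4-one | COc1ccc(CCc2cc(=O)c3c(o2)[C@@H](OCc4ccccc4)C=C[C@H]3O[Si](CC)(CC)CC)cc1OCc1ccccc1
F3 | step 9 | (3E,6E,8S)-8-(benzyloxy)-1-[3-(benzyloxy)-4-methoxyphenyl]-3-methoxy-7-(pyrrolidin-1-yl)deca-3,6,9-trien-5-one | CO/C(CCc1ccc(OC)c(OCc2ccccc2)c1)=C/C(=O)/C=C(/N1CCCC1)[C@@H](OCc1ccccc1)C=C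
F4 | step 9 | (3E,6Z,8S)-8-(benzyloxy)-1-[3-(benzyloxy)-4-methoxyphenyl]-6-iodo-3-methoxy-7-(pyrrolidin-1-yl)deca-3,6,9-trien-5-one | CO/C(CCc1ccc(OC)c(OCc2ccccc2)c1)=C/C(=O)/C(I)=C(/N1CCCC1)[C@@H](OCc1ccccc1)C=C
F5 | step 10 | 2-[(1S)-1-(benzyloxy)prop-2-en-1-yl]-6-{2-[3-(benzyloxy)-4-methoxyphenyl]ethyl}-3-(1-hydroxyprop-2-en-1-yl)-4H-pyran-4-one, both epimers at the carbinol carbon | COc1ccc(CCc2cc(=O)c(C(O)C=C)c(o2)[C@@H](OCc3ccccc3)C=C)cc1OCc1ccccc1
F6 | step 11 | 2-[(1S)-1-(benzyloxy)prop-2-en-1-yl]-6-{2-[3-(benzyloxy)-4-methoxyphenyl]ethyl}-3-{(R)-hydroxy[(2S)-oxiran-2-yl]methyl}-4H-pyran-4-one | COc1ccc(CCc2cc(=O)c([C@@H](O)[C@@H]3CO3)c(o2)[C@@H](OCc3ccccc3)C=C)cc1OCc1ccccc1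
F7 | step 14 | tert-butyl (5R,8S)-8-(benzyloxy)-2-{2-[3-(benzyloxy)-4-methoxyphenyl]ethyl}-4-oxo-5,8-dihydro-4H-chromen-5-yl carbonate | COc1ccc(CCc2cc(=O)c3c(o2)[C@@H](OCc4ccccc4)C=C[C@H]3OC(=O)OC(C)(C)C)cc1OCc1ccccc1
F8 | step 14 | tert-butyl (5S,6R,7R,8S)-8-(benzyloxy)-2-{2-[3-(benzyloxy)-4-methoxyphenyl]ethyl}-6,7-epoxy-4-oxo-5,6,7,8-tetrahydro-4H-chromen-5-yl carbonate (epoxide trans to O5 and O8) | COc1ccc(CCc2cc(=O)c3c(o2)[C@@H](OCc4ccccc4)[C@@H]5O[C@@H]5[C@H]3OC(=O)OC(C)(C)C)cc1OCc1ccccc1
F9 | step 14 | 5,6-cyclic carbonate of triol 23 (O5 and O6 joined through a carbonyl group, 7-hydroxyl free) | COc1ccc(CCc2cc(=O)c3c(o2)[C@@H](OCc4ccccc4)[C@H](O)[C@H]4OC(=O)O[C@@H]34)cc1OCc1ccccc1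
F10 | step 15 | (5S,6S,7R,8S)-7,8-bis(benzyloxy)-2-{2-[3-(benzyloxy)-4-methoxyphenyl]ethyl}-5,6-dihydroxy-5,6,7,8-tetrahydro-4H-chromen-4-one | COc1ccc(CCc2cc(=O)c3c(o2)[C@@H](OCc4ccccc4)[C@H](OCc4ccccc4)[C@@H](O)[C@H]3O)cc1OCc1ccccc1
A1 | alternative 1 | 7-iodo-2-methyl-4H-chromen-4-one | Cc1cc(=O)c2ccc(I)cc2o1
A2 | alternative 1 | (5S,6S)-5,6-dihydroxy-7-iodo-2-methyl-5,6-dihydro-4H-chromen-4-one | Cc1cc(=O)c2c(o1)C=C(I)[C@@H](O)[C@H]2O
A3 | alternative 2 | 2-{2-[3-(benzyloxy)-4-methoxyphenyl]ethyl}-5-(4-methylbenzenesulfinyl)-4H-pyran-4-one (single enantiomer, drawn without its sulfur configuration) | COc1ccc(CCc2cc(=O)c(co2)S(=O)c2ccc(C)cc2)cc1OCc1ccccc1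
A4 | alternative 2 | (1E,3E)-1,4-bis(tert-butyldimethylsilyloxy)buta-1,3-diene | CC(C)(C)[Si](C)(C)O/C=C/C=C/O[Si](C)(C)C(C)(C)C
A5 | alternative 2 | (5R,8S)-2-{2-[3-(benzyloxy)-4-methoxyphenyl]ethyl}-5,8-bis(tert-butyldimethylsilyloxy)-5,8-dihydro-4H-chromen-4-one | COc1ccc(CCc2cc(=O)c3c(o2)[C@@H](O[Si](C)(C)C(C)(C)C)C=C[C@H]3O[Si](C)(C)C(C)(C)C)cc1OCc1ccccc1
A6 | alternative 3 | 2-[(benzyloxy)methyl]-6-{2-[3-(benzyloxy)-4-methoxyphenyl]ethyl}-3-[(1S,2S)-1,2,3,3-tetrakis(benzyloxy)propyl]-4H-pyran-4-one | COc1ccc(CCc2cc(=O)c([C@H](OCc3ccccc3)[C@H](OCc3ccccc3)C(OCc3ccccc3)OCc3ccccc3)c(COCc3ccccc3)o2)cc1OCc1ccccc1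
A7 | alternative 3 | (5S,6S,7R,8S)-5,6,7,8-tetrakis(benzyloxy)-2-{2-[3-(benzyloxy)-4-methoxyphenyl]ethyl}-5,6,7,8-tetrahydro-4H-chromen-4-one | COc1ccc(CCc2cc(=O)c3c(o2)[C@@H](OCc4ccccc4)[C@H](OCc4ccccc4)[C@@H](OCc4ccccc4)[C@H]3OCc5ccccc5)cc1OCc1ccccc1
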